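**Plan**
- Numbering: lactone O1, C2(=O), C3, C4, C5; ring A is the 3-hydroxy-4,5-dimethoxyphenyl on the C3 CH2, ring B the 3,4-dimethoxyphenyl on the C4 CH2. Retrosynthetic cuts, in order: the benzyl mask on the ring A phenol, the bond between ring B and the CH2 on C4, O1–C5, the C3–CH2 bond to ring A, and the C=C joining the acetate unit to oxetan-3-one.
- Enabling feature: C4 bears two CH2 groups, C5 (bound to O1) and the CH2 leading to ring B. Held by one oxygen, they are the two CH2 groups of an oxetane and form a prochiral pair.
- Forward: oxetan-3-one is homologated to ethyl 2-(oxetan-3-yl)acetate, benzylated at the α-carbon with the ring A bromide and saponified. The lactone, the only ring formed, closes by opening the oxetane; the freed CH2OH becomes CH2Br and is joined to ring B; the phenol is unmasked last.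
- Stereochemistry: C4 comes from the chiral phosphoric acid, which decides which oxetane CH2 becomes C5. C3 is set afterwards by base equilibration to the trans lactone under control of C4.

Key step: step 8

Assumption: the phosphoric acid is used as the enantiomer that delivers the (4S) lactone.

**Step 1**
Reactants: 1 3-hydroxy-4,5-dimethoxybenzaldehyde
Product: 2 3-(benzyloxy)-4,5-dimethoxybenzaldehyde
Conditions: BnBr (1.1 equiv), K2CO3 (1.5 equiv), DMF, rt
Reagents that add atoms: benzyl bromide, BrCc1ccccc1
Why: Williamson etherification of the phenoxide masks the only acidic OH before the enolate and organometallic steps, and the benzyl ether is removable by hydrogenolysis at the end.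

**Step 2**
Reactants: 2 3-(benzyloxy)-4,5-dimethoxybenzaldehyde
Product: 3 [3-(benzyloxy)-4,5-dimethoxyphenyl]methanol
Conditions: NaBH4 (0.5 equiv), MeOH, 0 °C
Reagents that add atoms: none
Why: Borohydride reduction of an aromatic aldehyde to the benzylic alcohol is routine and leaves the aryl ethers untouched.

**Step 3**
Reactants: 3 [3-(benzyloxy)-4,5-dimethoxyphenyl]methanol
Product: 4 3-(benzyloxy)-4,5-dimethoxybenzyl bromide
Conditions: PBr3 (0.4 equiv), CH2Cl2, 0 °C; used promptly
Reagents that add atoms: phosphorus tribromide, BrP(Br)Br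
Why: Bromination of an electron-rich benzylic alcohol with PBr3 (displacement of the bromophosphite by bromide) gives the electrophile for the enolate alkylation under conditions that spare the benzyl ether.

**Step 4**
Reactants: 5 triethyl phosphonoacetate; 6 oxetan-3-one
Product: 8 ethyl 2-(oxetan-3-ylidene)acetate, via sodium phosphonate carbanion 7 (not isolated)
Conditions: NaH (1.05 equiv), THF, 0 °C; then 6, 0 °C to rt
Reagents that add atoms: none
Why: Horner–Wadsworth–Emmons olefination of the strained, unhindered ketone is fast and gives a single alkene because the oxetane side is symmetric.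

**Step 5**
Reactants: 8 ethyl 2-(oxetan-3-ylidene)acetate
Product: 9 ethyl 2-(oxetan-3-yl)acetate
Conditions: H2 (1 atm), 10% Pd/C, EtOAc, rt
Reagents that add atoms: none
Why: Heterogeneous catalytic hydrogenation of the strained exocyclic enoate leaves the oxetane intact, and it is placed before ring A enters so that no benzyl ether is exposed to it.

**Step 6**
Reactants: 9 ethyl 2-(oxetan-3-yl)acetate; 4 3-(benzyloxy)-4,5-dimethoxybenzyl bromide
Product: 11 ethyl 3-[3-(benzyloxy)-4,5-dimethoxyphenyl]-2-(oxetan-3-yl)propanoate (racemic), via lithium ester enolate 10 (not isolated)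
Conditions: LiN(iPr)2 (1.05 equiv), THF, −78 °C; then 4, −78 to −30 °C
Reagents that add atoms: none
Why: Alkylation of the kinetically formed ester lithium enolate with a reactive benzylic bromide forms the bond from the later C3 to the ring A CH2; the new centre is left racemic on purpose because it is equilibrated in step 11.

**Step 7**
Reactants: 11 ethyl 3-[3-(benzyloxy)-4,5-dimethoxyphenyl]-2-(oxetan-3-yl)propanoate
Product: 13 3-[3-(benzyloxy)-4,5-dimethoxyphenyl]-2-(oxetan-3-yl)propanoic acid (racemic), via its lithium carboxylate 12 (not isolated)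
Conditions: LiOH·H2O (1.5 equiv), THF/H2O, rt; then 1 M NaHSO4 (aq) to pH 4 at 0 °C, EtOAc extraction, evaporation below 20 °C; used at once
Reagents that add atoms: lithium hydroxide, [Li+].[OH-]
Why: Basic ester hydrolysis (saponification) does not touch the oxetane, and the acid is freed only at pH 4 and kept cold because oxetane carboxylic acids of this kind slowly lactonize on their own to racemic material.

**Step 8**
Reactants: 13 3-[3-(benzyloxy)-4,5-dimethoxyphenyl]-2-(oxetan-3-yl)propanoic acid
Product: 14 (4S)-3-[3-(benzyloxy)-4,5-dimethoxybenzyl]-4-(hydroxymethyl)dihydrofuran-2(3H)-one as a mixture of both C3 epimers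
Conditions: 3,3'-bis(2,4,6-triisopropylphenyl)-1,1'-binaphthyl-2,2'-diyl hydrogen phosphate (10 mol%, the enantiomer that gives 14), toluene (0.02 M), −20 °C
Reagents that add atoms: none
Why: The carboxyl group and the phosphoric acid form a doubly hydrogen-bonded pair that makes the phosphoric acid OH a stronger donor toward the oxetane oxygen and the carboxyl oxygen a better nucleophile; backside attack on one oxetane CH2 then forms O1–C5, driven by release of the four-ring strain, and leaves the former oxetane oxygen as the CH2OH on C4. The closest known reaction type is the chiral phosphoric acid-catalysed intramolecular desymmetrization of 3-substituted oxetanes by tethered oxygen nucleophiles, supported by phosphoric acid-catalysed openings of strained cyclic ethers by carboxylic acids. The lactone closes in the 5-exo-tet mode. C4 is not a reacting centre: its configuration follows only from which of the two CH2 arms the catalyst presents to the carboxyl, so the binaphthyl backbone with its 2,4,6-triisopropylphenyl walls is the controlling element. The step needs catalyst control that overrides the bias of the neighbouring racemic C3 centre and outruns the self-promoted racemic opening; the substrate helps because the oxetane carbon carries only H, the C3 centre sits on the nucleophile arm with H and a flexible benzyl as its distinguishing groups, and two-point binding of the carboxyl should make the catalysed path much faster than the background in cold, dilute toluene. Both enantiomers of 13 should therefore give the same (4S) centre, and the C3 mixture is corrected in step 11.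

**Step 9**
Reactants: 14 (4S)-3-[3-(benzyloxy)-4,5-dimethoxybenzyl]-4-(hydroxymethyl)dihydrofuran-2(3H)-one
Product: 15 (4R)-3-[3-(benzyloxy)-4,5-dimethoxybenzyl]-4-(bromomethyl)dihydrofuran-2(3H)-one as a mixture of both C3 epimers
Conditions: CBr4 (1.3 equiv), PPh3 (1.4 equiv), CH2Cl2, 0 °C
Reagents that add atoms: carbon tetrabromide, BrC(Br)(Br)Br
Why: Appel bromination converts the primary alcohol under neutral conditions, which avoids base-induced acyl transfer between the two oxygen-bearing arms of C4 (that would invert C4); C4 is not involved and only its descriptor changes from S to R by the priority rules.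

**Step 10**
Reactants: 15 (4R)-3-[3-(benzyloxy)-4,5-dimethoxybenzyl]-4-(bromomethyl)dihydrofuran-2(3H)-one; 16 4-bromo-1,2-dimethoxybenzene
Product: 17 (4R)-3-[3-(benzyloxy)-4,5-dimethoxybenzyl]-4-(3,4-dimethoxybenzyl)dihydrofuran-2(3H)-one as a mixture of both C3 epimers
Conditions: NiBr2(MeOCH2CH2OMe) (10 mol%), 4,4'-di-tert-butyl-2,2'-bipyridine (10 mol%), NaI (25 mol%), Zn dust (2 equiv), DMA, 60 °C; 16 (1.5 equiv)
Reagents that add atoms: none
Why: Nickel-catalysed reductive cross-electrophile coupling of a primary alkyl bromide with an aryl bromide tolerates lactones and benzyl ethers and needs no base, so the bromide cannot cyclize onto a C3 enolate; the radical sits on the exocyclic CH2, so C4 is retained.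

**Step 11**
Reactants: 17 (4R)-3-[3-(benzyloxy)-4,5-dimethoxybenzyl]-4-(3,4-dimethoxybenzyl)dihydrofuran-2(3H)-one
Product: 18 (3R,4R)-3-[3-(benzyloxy)-4,5-dimethoxybenzyl]-4-(3,4-dimethoxybenzyl)dihydrofuran-2(3H)-one (trans)
Conditions: NaOMe (0.3 equiv), MeOH/THF, 40 °C; then 1 M HCl, rt
Reagents that add atoms: none
Why: Base-mediated epimerization through the lactone enolate is a thermodynamic equilibration in which C3 is the only acidic stereocentre and the fixed C4 centre directs it to the more stable trans-dibenzyl lactone, while the acidic finish recloses any ring-opened hydroxy ester; residual cis isomer should be separable and can be resubmitted.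

**Step 12**
Reactants: 18 (3R,4R)-3-[3-(benzyloxy)-4,5-dimethoxybenzyl]-4-(3,4-dimethoxybenzyl)dihydrofuran-2(3H)-one
Product: 19 (3R,4R)-4-(3,4-dimethoxybenzyl)-3-(3-hydroxy-4,5-dimethoxybenzyl)dihydrofuran-2(3H)-one (CNP0246971.1)
Conditions: H2 (1 atm), 10% Pd/C, EtOAc/EtOH, rt
Reagents that add atoms: none
Why: Hydrogenolysis of the aryl benzyl ether frees the phenol under neutral conditions that leave the lactone, the methyl ethers and both stereocentres untouched.

**Compound list**
1 | 3-hydroxy-4,5-dimethoxybenzaldehyde | COc1cc(C=O)cc(O)c1OC | starting material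
2 | 3-(benzyloxy)-4,5-dimethoxybenzaldehyde | COc1cc(C=O)cc(OCc2ccccc2)c1OC | intermediate
3 | [3-(benzyloxy)-4,5-dimethoxyphenyl]methanol | COc1cc(CO)cc(OCc2ccccc2)c1OC | intermediate
4 | 3-(benzyloxy)-4,5-dimethoxybenzyl bromide | COc1cc(CBr)cc(OCc2ccccc2)c1OC | intermediate
5 | triethyl phosphonoacetate | CCOC(=O)CP(=O)(OCC)OCC | starting material
6 | oxetan-3-one | O=C1COC1 | starting material
7 | sodium salt of triethyl phosphonoacetate (formed in the flask, step 4) | [Na+].CCOC(=O)[CH-]P(=O)(OCC)OCC | intermediate
8 | ethyl 2-(oxetan-3-ylidene)acetate | CCOC(=O)C=C1COC1 | intermediate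
9 | ethyl 2-(oxetan-3-yl)acetate | CCOC(=O)CC1COC1 | intermediate
10 | lithium enolate of ethyl 2-(oxetan-3-yl)acetate (formed in the flask, step 6) | [Li+].CCOC([O-])=CC1COC1 | intermediate
11 | ethyl 3-[3-(benzyloxy)-4,5-dimethoxyphenyl]-2-(oxetan-3-yl)propanoate, racemic | CCOC(=O)C(Cc1cc(OCc2ccccc2)c(OC)c(OC)c1)C1COC1 | intermediate
12 | lithium 3-[3-(benzyloxy)-4,5-dimethoxyphenyl]-2-(oxetan-3-yl)propanoate, racemic (formed in the flask, step 7) | [Li+].[O-]C(=O)C(Cc1cc(OCc2ccccc2)c(OC)c(OC)c1)C1COC1 | intermediate
13 | 3-[3-(benzyloxy)-4,5-dimethoxyphenyl]-2-(oxetan-3-yl)propanoic acid, racemic | OC(=O)C(Cc1cc(OCc2ccccc2)c(OC)c(OC)c1)C1COC1 | intermediate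
14 | (4S)-3-[3-(benzyloxy)-4,5-dimethoxybenzyl]-4-(hydroxymethyl)dihydrofuran-2(3H)-one, both C3 epimers | OC[C@H]1COC(=O)C1Cc1cc(OCc2ccccc2)c(OC)c(OC)c1 | intermediate
15 | (4R)-3-[3-(benzyloxy)-4,5-dimethoxybenzyl]-4-(bromomethyl)dihydrofuran-2(3H)-one, both C3 epimers | BrC[C@H]1COC(=O)C1Cc1cc(OCc2ccccc2)c(OC)c(OC)c1 | intermediate
16 | 4-bromo-1,2-dimethoxybenzene | COc1ccc(Br)cc1OC | starting material
17 | (4R)-3-[3-(benzyloxy)-4,5-dimethoxybenzyl]-4-(3,4-dimethoxybenzyl)dihydrofuran-2(3H)-one, both C3 epimers | COc1ccc(C[C@H]2COC(=O)C2Cc2cc(OCc3ccccc3)c(OC)c(OC)c2)cc1OC | intermediate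
18 | (3R,4R)-3-[3-(benzyloxy)-4,5-dimethoxybenzyl]-4-(3,4-dimethoxybenzyl)dihydrofuran-2(3H)-one | COc1ccc(C[C@H]2COC(=O)[C@@H]2Cc2cc(OCc3ccccc3)c(OC)c(OC)c2)cc1OC | intermediate
19 | (3R,4R)-4-(3,4-dimethoxybenzyl)-3-(3-hydroxy-4,5-dimethoxybenzyl)dihydrofuran-2(3H)-one | COc1ccc(C[C@H]2COC(=O)[C@@H]2Cc2cc(O)c(OC)c(OC)c2)cc1OC | target

**Step count**
Total: 12 steps. Longest linear sequence: 10 steps (steps 1–3 and 6–12, from 1); the oxetane branch (steps 4 and 5) joins at step 6.

**Steps most likely to fail**

1. Step 8. The catalyst may not overrule the directing effect of the racemic C3 centre in one enantiomer of 13 (a mismatched pairing), and the self-promoted opening of the free acid may compete; either lowers the purity at C4. The fallback removes the C3 centre from the ring closure and brings ring A in afterwards. It sets out from 9, which is saponified (LiOH, then NaHSO4 at 0 °C) to 2-(oxetan-3-yl)acetic acid F1. This acid has no stereocentre, so the same phosphoric acid (whichever enantiomer gives F2) only has to tell two enantiotopic CH2 groups apart in closing (S)-4-(hydroxymethyl)dihydrofuran-2(3H)-one F2. Silylation (tert-butyldimethylsilyl chloride, imidazole, DMF) gives (R)-4-{[(tert-butyldimethylsilyl)oxy]methyl}dihydrofuran-2(3H)-one F3. Alkylation with 4 (LiN(iPr)2, THF, −78 °C) should occur anti to the C4 substituent, as is usual for 4-substituted butyrolactone enolates, and give (3R,4R)-3-[3-(benzyloxy)-4,5-dimethoxybenzyl]-4-{[(tert-butyldimethylsilyl)oxy]methyl}dihydrofuran-2(3H)-one F4. Desilylation with HF·pyridine in THF comes back to the route at 14, now as its (3R,4S) epimer alone; steps 9 to 12 follow unchanged.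

2. Step 10. Homocoupling or reduction of the alkyl bromide, slow activation of the electron-rich aryl bromide, or cyclization of the transient primary radical onto ring A may erode the coupling. The fallback replaces the radical cross-electrophile path by a two-electron cross-coupling of a preformed nucleophile. It sets out from 15, into which zinc is inserted (Zn dust, LiCl, THF, 50 °C) to give ({(3R)-4-[3-(benzyloxy)-4,5-dimethoxybenzyl]-5-oxotetrahydrofuran-3-yl}methyl)zinc bromide F5. Negishi coupling with 16 (Pd(OAc)2, 2-dicyclohexylphosphino-2',6'-dimethoxybiphenyl, THF, rt to 50 °C) comes back to the route at 17.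

3. Step 6. Self-condensation of the ester, double alkylation, or attack of the enolate on its own oxetane may consume the material. The fallback forms the same carbon skeleton without an ester enolate next to the oxetane. It sets out from 5 and 4: the sodium salt of 5 (NaH, THF) is alkylated with 4 to give ethyl 3-[3-(benzyloxy)-4,5-dimethoxyphenyl]-2-(diethoxyphosphoryl)propanoate F6. Horner–Wadsworth–Emmons reaction of F6 with 6 (NaH, THF) gives ethyl 3-[3-(benzyloxy)-4,5-dimethoxyphenyl]-2-(oxetan-3-ylidene)propanoate F7. Conjugate reduction of the strained enoate with NaBH4 and NiCl2·6H2O in EtOH at 0 °C, which spares the benzyl ether, comes back to the route at 11.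

**Further compounds**
F1 | step 8 | 2-(oxetan-3-yl)acetic acid | OC(=O)CC1COC1
F2 | step 8 | (S)-4-(hydroxymethyl)dihydrofuran-2(3H)-one | OC[C@H]1COC(=O)C1
F3 | step 8 | (R)-4-{[(tert-butyldimethylsilyl)oxy]methyl}dihydrofuran-2(3H)-one | CC(C)(C)[Si](C)(C)OC[C@H]1COC(=O)C1
F4 | step 8 | (3R,4R)-3-[3-(benzyloxy)-4,5-dimethoxybenzyl]-4-{[(tert-butyldimethylsilyl)oxy]methyl}dihydrofuran-2(3H)-one | CC(C)(C)[Si](C)(C)OC[C@H]1COC(=O)[C@@H]1Cc1cc(OCc2ccccc2)c(OC)c(OC)c1
F5 | step 10 | ({(3R)-4-[3-(benzyloxy)-4,5-dimethoxybenzyl]-5-oxotetrahydrofuran-3-yl}methyl)zinc bromide, both epimers at the benzyl-bearing carbon | Br[Zn]C[C@H]1COC(=O)C1Cc1cc(OCc2ccccc2)c(OC)c(OC)c1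
F6 | step 6 | ethyl 3-[3-(benzyloxy)-4,5-dimethoxyphenyl]-2-(diethoxyphosphoryl)propanoate | CCOC(=O)C(Cc1cc(OCc2ccccc2)c(OC)c(OC)c1)P(=O)(OCC)OCC
F7 | step 6 | ethyl 3-[3-(benzyloxy)-4,5-dimethoxyphenyl]-2-(oxetan-3-ylidene)propanoate | CCOC(=O)C(Cc1cc(OCc2ccccc2)c(OC)c(OC)c1)=C1COC1
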